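A percentage per hour read from the red or the amber run misleads for this flask, whose charge of solid X lies between theirs.

in all of them: D 19 mM (held)
- red: X 0.062 M; run made earlier
- amber: X 0.14 M; run made earlier
- flask: X 0.093 M; time 15 h

- red (time / h: Q / %, Z / %): 0.667: 3.2, 0; 1.33: 10.7, 0; 2.50: 18.6, 1.1; 5.00: 37.8, 14.6; 10.0: 76.3, 52.5
- amber (time / h: Q / %, Z / %): 2.00: 6.7, 1.0; 4.00: 13.1, 2.7; 5.00: 15.6, 5.7; 8.00: 26.3, 16.4; 10.0: 33.4, 22.8

(each reading ± 1 percentage point)

- percentages count the X that a species holds: one E counts as two
- Q is meant together with its Z
- solid, in amounts per volume of the solution: X, Z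
- at the start none of J is dissolved
- on the list of suspects stand: X <-> L; L + J -> Q; 2 L -> E; Z <-> Q; D <-> J; J -> G
- at the start none of X is in solution
- L means what is dissolved; the solid is not counted in it

1. the Q and Z together standing at 15 h, as a percentage of the X charged
2. concentration of L in solution at 15 h, in percent of saturation

Red's percentage pace at its last reading, held for the flask's 15 h, gives 114%, which passes the whole charge, so the charge itself is the upper bound. Amber's pace gives 50.1%, the lower bound. The bracket tightens in concentration: red gained 4.73 mM h⁻¹ and amber 4.68 mM h⁻¹, although amber held about twice the X. This is the output rate, the concentration of Q and Z gained per hour, zero-order in the charge. Over 15 h it brackets the flask at 75.4% to 76.3%.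

Going round once more, the upper figure leaves 22.0 mM of X outside Q and Z in the flask. That is more than the 14.7 mM red had left on its straight line, so the rate may be carried to the end. The readings hold no [L], so this reckoning gives no figure for it. The forecast says 75%, close to the bracket's lower edge, and 92% of saturation, holding that “solid probably survives and L stays near saturation”.

The flask gives 76.1%, close to the bracket's upper figure, with [L] at 7.07% of saturation.

    X ⇌ L, rate k1*(cs1 - [L]) while solid is left; crystals form when [L] > cs1 (solubility = 8.40 mM, k = 0.620 h⁻¹)
    L + J → Q (k = 480 L mol⁻¹ h⁻¹)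
    2 L → E (k = 97.0 L mol⁻¹ h⁻¹)
    Z ⇌ Q, rate k4*(cs4 - [Q]) while solid is left; crystals form when [Q] > cs4 (solubility = 13.0 mM, k = 3.80 h⁻¹)
    D ⇌ J, rate k5*(csat - [J]) (kL = 2.10 h⁻¹)
    J → G (k = 3.50 × 10⁻⁴ h⁻¹)

Dissolving X runs at most at 5.21 mM h⁻¹ while solid is left, the rate constant times the saturation concentration of L, and the output rate read from the red run is nearly all of that. Setting the two equal, with E neglected, puts [L] near 9.21% of saturation, beside the flask's 7.07%. Charged with 0.37 M of X, the neighbour flask reckons at 19.2% by the same rate, and it stands at 19.1%.

The readings were computed on assumed constants; the scatter is artificial.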